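**Assumptions:** The target has no stereocentre and no stereogenic double bond, so it is a single achiral compound and no enantiocontrol is needed. In step 1, BF3·OEt2 is the reaction medium and Lewis-acid promoter; it stands outside the balanced equation (1 + 2 → 3 + H2O) and is destroyed only at the quench.

## Retrosynthetic overview

1. Both benzene rings are bought with all five methoxy groups in place: 3,4-dimethoxyphenol (1) is ring A, and 2,3,4-trimethoxyphenylacetic acid (2) is ring B plus C3.
2. C4–C4a disconnection: ortho-acylation of 1 by 2 gives the deoxybenzoin (3).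
3. C2 is a one-carbon unit from DMF-DMA: enaminone (4) forms from 3 and closes the γ-pyranone, the only ring made, to give the target (5).

## Route

Step 1
Reactants: 1 3,4-dimethoxyphenol; 2 2,3,4-trimethoxyphenylacetic acid
Product: 3 1-(2-hydroxy-4,5-dimethoxyphenyl)-2-(2,3,4-trimethoxyphenyl)ethan-1-one
Conditions: BF3·OEt2 (neat, ca. 8 equiv), 85 °C, 3 h, N2; then aq. NaOAc
Reagents that add atoms: none
Why: BF3-promoted Friedel–Crafts acylation by the free acid goes at C6 of 1, the only position that is ortho to OH, para to the 3-OMe and not flanked by two substituents, and the hydrogen-bonded ortho-hydroxy ketone formed is deactivated against a second acylation; no stereocentre is formed.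

Step 2
Reactants: 3 1-(2-hydroxy-4,5-dimethoxyphenyl)-2-(2,3,4-trimethoxyphenyl)ethan-1-one
Product: 5 6,7,2',3',4'-pentamethoxyisoflavone, via enaminone 4 (not isolated)
Conditions: DMF-DMA (3 equiv), toluene, 100 °C, 4 h
Reagents that add atoms: N,N-dimethylformamide dimethyl acetal (DMF-DMA), COC(OC)N(C)C
Why: Amide-acetal condensation at the doubly activated benzylic CH2 gives enaminone 4, whose ortho-phenol adds to the β-carbon and expels Me2NH (addition–elimination cyclisation, the DMF-DMA isoflavone synthesis) to aromatise the pyranone; the aryl methyl ethers are inert and no stereocentre is formed.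

## Compound list

1 | 3,4-dimethoxyphenol | COc1ccc(O)cc1OC | starting material
2 | 2,3,4-trimethoxyphenylacetic acid | COc1ccc(CC(=O)O)c(OC)c1OC | starting material
3 | 1-(2-hydroxy-4,5-dimethoxyphenyl)-2-(2,3,4-trimethoxyphenyl)ethan-1-one (achiral) | COc1cc(O)c(C(=O)Cc2ccc(OC)c(OC)c2OC)cc1OC | intermediate
4 | (E)-3-(dimethylamino)-1-(2-hydroxy-4,5-dimethoxyphenyl)-2-(2,3,4-trimethoxyphenyl)prop-2-en-1-one (not isolated; E drawn, the geometry is lost on cyclisation) | COc1cc(O)c(C(=O)/C(=C/N(C)C)c2ccc(OC)c(OC)c2OC)cc1OC | intermediate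
5 | 6,7,2',3',4'-pentamethoxyisoflavone = 6,7-dimethoxy-3-(2,3,4-trimethoxyphenyl)-4H-chromen-4-one (achiral) | COc1cc2occ(-c3ccc(OC)c(OC)c3OC)c(=O)c2cc1OC | target

## Totals and risks

Total step count: 2.
Longest linear sequence: 2 steps (1 and 2 are joined in step 1).

The route has only two steps, so both are ranked and there is no third.

**Most likely to fail: step 1.** Hot BF3 may attack acid 2 (self-acylation of its electron-rich ring, loss of the 2-OMe) or give a poor yield of 3. The fallback sets out from 1 and comes back to the route at 5; it makes the C3–aryl bond by cross-coupling instead of acylation. Compound 1 is acetylated ortho to OH with AcOH in BF3·OEt2 at 90 °C to give 1-(2-hydroxy-4,5-dimethoxyphenyl)ethan-1-one F1, which can also be bought. DMF-DMA in toluene at 100 °C converts it to (E)-3-(dimethylamino)-1-(2-hydroxy-4,5-dimethoxyphenyl)prop-2-en-1-one F2. Iodine in CHCl3 at rt then causes iodocyclisation to 3-iodo-6,7-dimethoxy-4H-chromen-4-one F3. Suzuki–Miyaura coupling of F3 with commercial 2,3,4-trimethoxyphenylboronic acid (COc1ccc(B(O)O)c(OC)c1OC; Pd(dppf)Cl2 5 mol %, Na2CO3, DME/H2O, 80 °C) gives 5 directly, so neither 2, 3 nor step 2 is needed.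

**Second: step 2.** The intermolecular condensation at the benzylic CH2 next to the 2'-OMe ring may stall, or may stop at enaminone 4. The fallback sets out from 3 and comes back to the route at 5; it brings in C2 at the oxalate oxidation level by an intramolecular condensation (Baker–Ollis approach). Compound 3 is treated with ethyl chlorooxoacetate (CCOC(=O)C(=O)Cl) in pyridine, 0 °C to rt; the phenol is O-acylated and the ring closes with loss of water to give ethyl 6,7-dimethoxy-4-oxo-3-(2,3,4-trimethoxyphenyl)-4H-chromene-2-carboxylate F4. Saponification (aq. NaOH, acetone, rt; then HCl) gives 6,7-dimethoxy-4-oxo-3-(2,3,4-trimethoxyphenyl)-4H-chromene-2-carboxylic acid F5. Thermal decarboxylation of F5 (Cu powder, quinoline, 200 °C) gives 5.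

## Further compounds

F1 | step 1 | 1-(2-hydroxy-4,5-dimethoxyphenyl)ethan-1-one | COc1cc(O)c(C(C)=O)cc1OC
F2 | step 1 | (E)-3-(dimethylamino)-1-(2-hydroxy-4,5-dimethoxyphenyl)prop-2-en-1-one | COc1cc(O)c(C(=O)/C=C/N(C)C)cc1OC
F3 | step 1 | 3-iodo-6,7-dimethoxy-4H-chromen-4-one | COc1cc2occ(I)c(=O)c2cc1OC
F4 | step 2 | ethyl 6,7-dimethoxy-4-oxo-3-(2,3,4-trimethoxyphenyl)-4H-chromene-2-carboxylate | CCOC(=O)c1oc2cc(OC)c(OC)cc2c(=O)c1-c1ccc(OC)c(OC)c1OC
F5 | step 2 | 6,7-dimethoxy-4-oxo-3-(2,3,4-trimethoxyphenyl)-4H-chromene-2-carboxylic acid | OC(=O)c1oc2cc(OC)c(OC)cc2c(=O)c1-c1ccc(OC)c(OC)c1OC
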